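**Plan**

1. Numbering used throughout: O1–C2(CH3)–C3(aryl)–O4 in the dioxine ring, helper carboxyl group on C5 (next to the carbon that carries O4), allyl group on C6. The retrosynthesis cuts C6–allyl (carboxylate-directed C–H allylation, the C5 carboxyl group then leaves as CO2), then C3–aryl (arylzinc plus cyclic oxocarbenium ion), then O1–C2 by undoing a 1,2-oxygen shift, which contracts the six-membered 1,4-dioxine ring to a five-membered 1,3-benzodioxole.
2. Enabling feature: the O1–C2H(CH3)–C3H(Ar)–O4 unit is a disguised α-oxygenated acetal. With O1 and O4 both on C3 (the acetal carbon of a 1,3-benzodioxole) and a leaving group on C2, a shift of O1 from C3 to C2 grows the five-membered ring to the six-membered ring and leaves C3 as an O4-stabilised cation that takes the aryl group.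
3. Forward order: dioxole ring first (catechol 1 plus 1,1-dichloroacetone), CBS reduction, ring expansion with arylation (dioxine ring and both stereocentres), ester hydrolysis, ortho-allylation, protodecarboxylation.
4. Helper: the ester on C5 is ortho to O4 and so makes O1 the more nucleophilic oxygen, which fixes which oxygen migrates. As the acid it later directs the allyl group to C6, para to O1 and meta to O4, and is then removed.
5. Stereochemistry: C2 (R) comes from the CBS-set (S)-carbinol by one inversion during the shift; C3 (R) comes from addition of the aryl group anti to the C2 methyl group (trans ring); the acetal stereocentre is erased in the oxocarbenium ion.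

Key step: step 3

Assumption: compound 5 is used as the purchased THF solution, and the (S) descriptor of the carbinol in 4 is assigned from the usual CBS model.

Step 1
Reactants: 1 methyl 2,3-dihydroxybenzoate; 2 1,1-dichloropropan-2-one
Product: 3 methyl 2-acetyl-1,3-benzodioxole-4-carboxylate (racemic at the acetal carbon)
Conditions: K2CO3, KI (cat.), DMF, 70 °C
Reagents that add atoms: none
Why: Double Williamson-type O-alkylation of a catechol by a geminal dihalide (the way methylenedioxy rings and benzodioxole-2-carboxylates are made), with SN2 at the α-halo ketone carbon followed by fast five-membered closure of the α-chloro ether; no stereocentre of the target is set.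

Step 2
Reactants: 3 methyl 2-acetyl-1,3-benzodioxole-4-carboxylate
Product: 4 methyl 2-[(1S)-1-hydroxyethyl]-1,3-benzodioxole-4-carboxylate (both acetal epimers)
Conditions: (R)-2-methyl-CBS-oxazaborolidine (cat.), BH3·SMe2, THF, −20 °C; MeOH quench
Reagents that add atoms: none
Why: Corey–Bakshi–Shibata reduction, in which the catalyst should distinguish the large dioxolyl group from the methyl group and deliver hydride to give the (S)-carbinol; the acetal carbon is stereogenic only through the remote ester, so both epimers should be reduced in the same sense, and the aryl ester should survive borane at this temperature.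

Step 3
Reactants: 4 methyl 2-[(1S)-1-hydroxyethyl]-1,3-benzodioxole-4-carboxylate; 5 (3,4,5-trimethoxyphenyl)magnesium bromide
Product: 9 methyl (2R,3R)-2-methyl-3-(3,4,5-trimethoxyphenyl)-2,3-dihydro-1,4-benzodioxine-5-carboxylate, via arylzinc bromide 6 (not isolated), via secondary triflate 7 (not isolated), via cyclic oxocarbenium triflate 8 (not isolated)
Conditions: Tf2O, 2,6-di-tert-butyl-4-methylpyridine, CH2Cl2, −78 to 0 °C; then 6 (from 5 and ZnBr2, THF, 0 °C), −78 °C to rt
Reagents that add atoms: none
Why: Proposed new method: the secondary triflate 7 is displaced from the rear by a lone pair of the neighbouring acetal oxygen (3-exo-tet, bridged oxiranium ion), and cleavage of the old bond from this oxygen to the acetal carbon moves the oxygen onto the CH(CH3) carbon, so that the five-membered dioxole ring becomes the six-membered 1,4-dioxine ring as the oxocarbenium ion 8, which is held by the second oxygen and then takes up the aryl group from 6. The closest known reaction types are the 1,2-shift of an anomeric oxygen to C2 in pyranoside 2-O-triflates and in deoxofluorination of glycosides, the ring expansion of 2-(1-haloalkyl)-1,3-dithiolanes to dihydro-1,4-dithiins, and the addition of arylzinc reagents to glycosyl oxocarbenium ions. The six-membered ring is closed by this 1,2-oxygen shift alone, without an end-to-end cyclisation. The CH(CH3) centre should become R by the single inversion of the catalyst-set (S)-carbinol, and the aryl-bearing centre should become R because the arylzinc adds to the planar oxocarbenium carbon on the face away from the adjacent methyl group, which gives the trans ring. The step needs the oxygen meta to the ester to be the one that migrates, and the CO2Me group should secure this because it takes electron density from the ortho oxygen by conjugation and shields it, while departure of triflate makes the choice irreversible. The mixture of acetal epimers converges because the acetal carbon is planar in 8, and an arylzinc is chosen because it should leave the methyl ester intact.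

Step 4
Reactants: 9 methyl (2R,3R)-2-methyl-3-(3,4,5-trimethoxyphenyl)-2,3-dihydro-1,4-benzodioxine-5-carboxylate
Product: 10 (2R,3R)-2-methyl-3-(3,4,5-trimethoxyphenyl)-2,3-dihydro-1,4-benzodioxine-5-carboxylic acid
Conditions: LiOH, THF/MeOH/H2O, 50 °C; then aq. HCl
Reagents that add atoms: lithium hydroxide, [Li+].[OH-]
Why: Ester saponification (acyl–oxygen cleavage by hydroxide), which touches neither the benzylic ether ring nor the two stereocentres because neither centre carries an acidic hydrogen.

Step 5
Reactants: 10 (2R,3R)-2-methyl-3-(3,4,5-trimethoxyphenyl)-2,3-dihydro-1,4-benzodioxine-5-carboxylic acid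
Product: 11 (2R,3R)-2-methyl-6-(prop-2-en-1-yl)-3-(3,4,5-trimethoxyphenyl)-2,3-dihydro-1,4-benzodioxine-5-carboxylic acid
Conditions: allyl acetate, [RuCl2(p-cymene)]2 (cat.), K3PO4, MeCN, 50 °C
Reagents that add atoms: allyl acetate, C=CCOC(C)=O
Why: Carboxylate-directed ortho C–H allylation of a benzoic acid by a divalent ruthenium carboxylate (cyclometalation at C6, the only free ortho C–H, then insertion of allyl acetate and β-acetoxy elimination), which should place the allyl group para to O1 and meta to O4 without forming a stereocentre.

Step 6
Reactants: 11 (2R,3R)-2-methyl-6-(prop-2-en-1-yl)-3-(3,4,5-trimethoxyphenyl)-2,3-dihydro-1,4-benzodioxine-5-carboxylic acid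
Product: 12 (2R,3R)-2-methyl-6-(prop-2-en-1-yl)-3-(3,4,5-trimethoxyphenyl)-2,3-dihydro-1,4-benzodioxine (target CNP0000093.2)
Conditions: Ag2CO3 (cat.), AcOH (cat.), DMSO, 120 °C
Reagents that add atoms: none
Why: Silver-catalysed protodecarboxylation of an ortho,ortho-disubstituted benzoic acid (loss of CO2 from the silver carboxylate and protonation of the aryl–silver species), which should be eased by the flanking alkoxy and allyl groups and removes the helper without touching the stereocentres.

**Compound list**

1 | methyl 2,3-dihydroxybenzoate | COC(=O)c1cccc(O)c1O | starting material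
2 | 1,1-dichloropropan-2-one | CC(=O)C(Cl)Cl | starting material
3 | methyl 2-acetyl-1,3-benzodioxole-4-carboxylate (racemic) | CC(=O)C1Oc2cccc(C(=O)OC)c2O1 | intermediate
4 | methyl 2-[(1S)-1-hydroxyethyl]-1,3-benzodioxole-4-carboxylate (both acetal epimers) | C[C@H](O)C1Oc2cccc(C(=O)OC)c2O1 | intermediate
5 | (3,4,5-trimethoxyphenyl)magnesium bromide | COc1cc([Mg]Br)cc(OC)c1OC | starting material
6 | (3,4,5-trimethoxyphenyl)zinc bromide | COc1cc([Zn]Br)cc(OC)c1OC | intermediate
7 | methyl 2-[(1S)-1-{[(trifluoromethyl)sulfonyl]oxy}ethyl]-1,3-benzodioxole-4-carboxylate | C[C@H](OS(=O)(=O)C(F)(F)F)C1Oc2cccc(C(=O)OC)c2O1 | intermediate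
8 | (2R)-5-(methoxycarbonyl)-2-methyl-2H-1,4-benzodioxin-4-ium trifluoromethanesulfonate | COC(=O)c1cccc2c1[O+]=C[C@@H](C)O2.[O-]S(=O)(=O)C(F)(F)F | intermediate
9 | methyl (2R,3R)-2-methyl-3-(3,4,5-trimethoxyphenyl)-2,3-dihydro-1,4-benzodioxine-5-carboxylate | COC(=O)c1cccc2c1O[C@H](c1cc(OC)c(OC)c(OC)c1)[C@@H](C)O2 | intermediate
10 | (2R,3R)-2-methyl-3-(3,4,5-trimethoxyphenyl)-2,3-dihydro-1,4-benzodioxine-5-carboxylic acid | OC(=O)c1cccc2c1O[C@H](c1cc(OC)c(OC)c(OC)c1)[C@@H](C)O2 | intermediate
11 | (2R,3R)-2-methyl-6-(prop-2-en-1-yl)-3-(3,4,5-trimethoxyphenyl)-2,3-dihydro-1,4-benzodioxine-5-carboxylic acid | OC(=O)c1c(CC=C)ccc2c1O[C@H](c1cc(OC)c(OC)c(OC)c1)[C@@H](C)O2 | intermediate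
12 | (2R,3R)-2-methyl-6-(prop-2-en-1-yl)-3-(3,4,5-trimethoxyphenyl)-2,3-dihydro-1,4-benzodioxine | C=CCc1ccc2c(c1)O[C@H](c1cc(OC)c(OC)c(OC)c1)[C@@H](C)O2 | target

**Step count**

Total steps: 6. Longest linear sequence: 6 steps (1 → 3 → 4 → 9 → 10 → 11 → 12).

**Steps most likely to fail**

Step 3. Several processes may compete:
- migration of the ester-flanked oxygen, which would give the other ring orientation;
- a 1,2-hydride shift from the acetal carbon to a dioxolenium ion;
- loss of a proton from the oxocarbenium ion;
- poor facial selectivity in the arylation.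

The fallback uses known chemistry, sets out from 1 and comes back at 9. The dianion of 1 (NaH, DMF) should be alkylated at the 3-oxygen, the phenoxide not tied to the ester, by methyl (S)-2-chloropropanoate with inversion, to give methyl (2R)-2-[2-hydroxy-3-(methoxycarbonyl)phenoxy]propanoate F1. Acid-catalysed lactonisation (TsOH, toluene, reflux) should give methyl (2R)-2-methyl-3-oxo-2,3-dihydro-1,4-benzodioxine-5-carboxylate F2. One equivalent of 5 at −78 °C should open this aryl-ester lactone to methyl 2-hydroxy-3-{[(2R)-1-oxo-1-(3,4,5-trimethoxyphenyl)propan-2-yl]oxy}benzoate F3. NaBH4 should reduce it to methyl 2-hydroxy-3-{[(2R)-1-hydroxy-1-(3,4,5-trimethoxyphenyl)propan-2-yl]oxy}benzoate F4, where either carbinol epimer serves. BF3·OEt2 in CH2Cl2 should then close the ring through the trimethoxybenzyl cation to the thermodynamically preferred trans ester 9.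

Step 1. Base-induced self-condensation or Favorskii-type rearrangement of the dichloroketone, or C-alkylation, may outrun the double O-alkylation. The fallback sets out from 1 and comes back at 4, so it also replaces step 2 by the chiral pool. Acid-catalysed acetalisation of 1 with (S)-2-(benzyloxy)propanal (TsOH, toluene, water removal) should give methyl 2-[(1S)-1-(benzyloxy)ethyl]-1,3-benzodioxole-4-carboxylate F5, and hydrogenolysis (H2, Pd/C, EtOAc) should give 4.

Step 5. Cyclometalation next to the ortho oxygen may be slow, and the new double bond may migrate into conjugation or be attacked by the carboxylate. The fallback sets out from 10 and comes back at 11. Carboxylate-directed ortho-iodination with Pd(OAc)2 (cat.), PhI(OAc)2 and I2 should give (2R,3R)-6-iodo-2-methyl-3-(3,4,5-trimethoxyphenyl)-2,3-dihydro-1,4-benzodioxine-5-carboxylic acid F6. Stille coupling of F6 with allyltributylstannane and Pd(PPh3)4 should give 11.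

**Further compounds**

F1 | step 3 | methyl (2R)-2-[2-hydroxy-3-(methoxycarbonyl)phenoxy]propanoate | COC(=O)c1cccc(O[C@H](C)C(=O)OC)c1O
F2 | step 3 | methyl (2R)-2-methyl-3-oxo-2,3-dihydro-1,4-benzodioxine-5-carboxylate | COC(=O)c1cccc2c1OC(=O)[C@@H](C)O2
F3 | step 3 | methyl 2-hydroxy-3-{[(2R)-1-oxo-1-(3,4,5-trimethoxyphenyl)propan-2-yl]oxy}benzoate | COC(=O)c1cccc(O[C@H](C)C(=O)c2cc(OC)c(OC)c(OC)c2)c1O
F4 | step 3 | methyl 2-hydroxy-3-{[(2R)-1-hydroxy-1-(3,4,5-trimethoxyphenyl)propan-2-yl]oxy}benzoate (carbinol epimers) | COC(=O)c1cccc(O[C@H](C)C(O)c2cc(OC)c(OC)c(OC)c2)c1O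
F5 | step 1 | methyl 2-[(1S)-1-(benzyloxy)ethyl]-1,3-benzodioxole-4-carboxylate | C[C@H](OCc1ccccc1)C1Oc2cccc(C(=O)OC)c2O1
F6 | step 5 | (2R,3R)-6-iodo-2-methyl-3-(3,4,5-trimethoxyphenyl)-2,3-dihydro-1,4-benzodioxine-5-carboxylic acid | OC(=O)c1c(I)ccc2c1O[C@H](c1cc(OC)c(OC)c(OC)c1)[C@@H](C)O2
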